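The first decision is to look at the substrate charge of these flasks before the bath, by asking how much target the reagent can pay for.

| flask | substrate | reagent | temperature | remark | time |
|---|---|---|---|---|---|
| spring | 0.046 M | 0.0288 M | 75 °C | run made earlier |  |
| dusk | 0.060 M | 0.0288 M | 88 °C | run made earlier |  |
| south-east | 0.032 M | 0.0288 M | 95 °C |  | 15 min |
| south | 0.050 M | 0.0288 M | 80 °C |  | 15 min |
| north-east | 0.032 M | 0.0288 M | 80 °C |  | 15 min |
| south-west | 0.050 M | 0.0288 M | 95 °C |  | 15 min |

| run | time / min | target / % | substrate / % |
|---|---|---|---|
| spring | 0.667 | 5.5 | 89.3 |
| spring | 2.00 | 12.5 | 79.2 |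
| spring | 4.00 | 23.0 | 61.5 |
| spring | 5.00 | 27.1 | 58.2 |
| spring | 8.00 | 36.5 | 43.5 |
| dusk | 0.667 | 12.2 | 76.8 |
| dusk | 2.00 | 25.9 | 56.5 |
| dusk | 4.00 | 31.7 | 42.5 |
| dusk | 5.00 | 33.3 | 41.0 |
| dusk | 8.00 | 34.4 | 36.1 |

(scatter of a reading: 1 percentage point)

- the flasks put in order of amount of target, in percent of the substrate charged, best first, at 15 min (south-east / south / north-east / south-west)
- the amount of target, in percent of the substrate charged of the flask you put first, at 15 min
- the amount of target, in percent of the substrate charged of the flask you put last, at 15 min

- percentages count the substrate that a species holds: one side product A counts as two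
- the numbers in the tables scatter with a standard deviation of 1 percentage point
- steps that have been proposed: substrate <-> tautomer; substrate + reagent -> isomer of the product; tautomer -> side product B; substrate + tautomer -> side product A; reagent + tautomer -> target

In the dusk run, target gains 1.1 percentage points between 5.00 min and 8.00 min, about the scatter of a reading, while 36.1 % of the substrate still stands. The simplest reading, an assumption at this point, is that reagent is the limiting reagent of the dusk run and that target has stopped with it. Target then holds 71.7 % of the reagent charge, and this reagent share, the part of the reagent that ends as target, is a reading taken at 88 °C.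

Multiplied by the ratio of reagent to substrate charged, the share gives an allowance of target as a fraction of the substrate. That allowance is 41.3 % for south and south-west, and it is larger, 64.5 %, for north-east and south-east. Reckoned from one share, it gives the same figure for two flasks of equal substrate charge.

Time comes from the fraction left. The spring substrate falls to 43.5 % by 8.00 min, a first-order constant of 0.104 min⁻¹, which would leave 21.0 % at 15 min. My own rough estimate for the 0.032 M flasks, both warmer than spring, is therefore the allowance times the fraction used, 51.0 %, or somewhat more.

The forecast gives south-east > north-east > south > south-west, with 56 % on top, higher than my estimate, and 40 % last, and it holds of the 0.050 M flasks that “Higher temperature gains nothing there and probably costs slightly”.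

The flasks give south-east > north-east > south > south-west, from 58.9 % in south-east to 39.0 % in south-west, within the forecast's margins.

    substrate ⇌ tautomer (K = 0.0970, k = 0.00240 s⁻¹, Ea = 95.0 kJ mol⁻¹, ΔH = −39.0 kJ mol⁻¹)
    substrate + reagent → isomer of the product (k = 0.0460 L mol⁻¹ s⁻¹, Ea = 83.0 kJ mol⁻¹)
    tautomer → side product B (k = 8.50 × 10⁻⁴ s⁻¹, Ea = 118 kJ mol⁻¹)
    substrate + tautomer → side product A (k = 0.120 L mol⁻¹ s⁻¹, Ea = 67.0 kJ mol⁻¹)
    reagent + tautomer → target (k = 5.40 L mol⁻¹ s⁻¹, Ea = 56.0 kJ mol⁻¹)
    (constants at 80 °C)

In south-west at 1.09 min, the step from reagent and tautomer to target uses reagent 2.4 times as fast as the step to the isomer of the product. At 15.0 min, south-west holds 0 % of its reagent beside 21 % of its substrate, and target stands at 67.7 % of the reagent charge, against the 71.7 % read from the dusk run. A neighbouring flask, the same as south-west but with 0.017 M of reagent, has an allowance of 24.4 %, and the computed flask gives 24.3 %.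

(Readings and results are calculated from invented constants; noise was put on by code.)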